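## Retrosynthetic overview

1. The target is the ester of a butenolide acid (ring B half) with the primary alcohol of a ring-opened hydroxy lactone (ring A half). Apart from protecting groups, the butenolide acid is this hydroxy lactone minus water, so one monomer serves both halves. The last C–O bond is made on the carboxylate of the opened lactone, which cannot relactonise.
2. The monomer comes from a 3a-hydroxy alkylidene lactone by conjugate vinylation, ozonolysis, bromo-Wittig olefination and Stille hydroxymethylation. The alkylidene lactone comes from a C7 allyl selenide by a selenoxide [2,3] shift that relays C7 to C3a.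
3. The allyl selenide is made in the key step from a cyclopentenylmethyl diazoacetate. The carbene carbon (future C7a) is inserted into the C=C bond of the five-membered ring by cyclopropanation and electrocyclic opening, which builds lactone, tetrasubstituted alkene and six-membered ring in one operation.
4. Enabling feature: the five-membered lactone ring (C1, O2, C3) is fused to the C3a–C7a edge of the carbocycle. Its C3–O2–C1 chain can therefore act as the tether that ties C7a to C3a and forces the leaving group on C7a endo, cis to C4 and C6.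
5. Ring order: the cyclopentene comes first (from cyclopentenone, isopropyl centre set by asymmetric conjugate addition). Lactone and cyclopropane follow, then the six-membered carbocycle by expansion, all three in the same step. Ring A is the same carbocycle kept hydrated.

Key step: step 5

Assumption: the sense of induction of the phosphoramidite in step 1 is not predicted here; the ligand antipode that gives the R enol triflate is used.

Locants: isobenzofuran-1(3H)-one numbering throughout (C1 carbonyl, O2, C3 methylene, C3a, C4, C5, C6 isopropyl carbon, C7, C7a). β is the face of the isopropyl group and α the opposite face.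

## Route

Step 1
Reactants: 1 cyclopent-2-en-1-one; 2 diisopropylzinc
Product: 4 (R)-3-isopropylcyclopent-1-en-1-yl trifluoromethanesulfonate, via zinc enolate 3 (not isolated)
Conditions: Cu(OTf)2 (2 mol %), BINOL-derived bis(1-phenylethyl)amine phosphoramidite (4 mol %), iPr2Zn (1.2 equiv), toluene, −30 °C, slow addition of 1; then Tf2O (1.5 equiv), −30 to 0 °C
Reagents that add atoms: diisopropylzinc CC(C)[Zn]C(C)C; trifluoromethanesulfonic anhydride O=S(=O)(OS(=O)(=O)C(F)(F)F)C(F)(F)F
Why: Copper-catalysed enantioselective conjugate addition of a dialkylzinc to a cyclic enone sets the isopropyl stereocentre under ligand control, and O-triflation of the regiodefined zinc enolate fixes the double bond next to that centre.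

Step 2
Reactants: 4 (R)-3-isopropylcyclopent-1-en-1-yl trifluoromethanesulfonate; 5 (tributylstannyl)methanol
Product: 6 [(R)-3-isopropylcyclopent-1-en-1-yl]methanol
Conditions: Pd(PPh3)4 (5 mol %), LiCl (3 equiv), THF, 65 °C
Reagents that add atoms: (tributylstannyl)methanol CCCC[Sn](CO)(CCCC)CCCC
Why: Stille hydroxymethylation (oxidative addition of the enol triflate to zerovalent palladium, then transfer of CH2OH from tin) should keep the alkene position and leave the stereocentre untouched.

Step 3
Reactants: 6 [(R)-3-isopropylcyclopent-1-en-1-yl]methanol; 7 bromoacetyl bromide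
Product: 8 [(R)-3-isopropylcyclopent-1-en-1-yl]methyl 2-bromoacetate
Conditions: BrCH2COBr (1.5 equiv), NaHCO3 (3 equiv), MeCN, 0 °C
Reagents that add atoms: bromoacetyl bromide BrCC(=O)Br
Why: This is a plain O-acylation of a primary allylic alcohol under weakly basic conditions, the first half of the ditosylhydrazine route to diazoacetates.

Step 4
Reactants: 8 [(R)-3-isopropylcyclopent-1-en-1-yl]methyl 2-bromoacetate
Product: 9 [(R)-3-isopropylcyclopent-1-en-1-yl]methyl 2-diazoacetate
Conditions: TsNHNHTs (2 equiv), DBU (5 equiv), THF, 0 °C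
Reagents that add atoms: N,N'-ditosylhydrazine Cc1ccc(cc1)S(=O)(=O)NNS(=O)(=O)c1ccc(C)cc1
Why: N-alkylation of ditosylhydrazine by the bromoacetate followed by twofold base-induced loss of sulfinate is the standard diazoacetate synthesis from bromoacetates, and it tolerates the alkene.

Step 5
Reactants: 9 [(R)-3-isopropylcyclopent-1-en-1-yl]methyl 2-diazoacetate
Product: 13 (6R,7R)-6-isopropyl-7-(phenylselanyl)-4,5,6,7-tetrahydroisobenzofuran-1(3H)-one, via bromodiazoacetate 10 (not isolated), via endo-bromocyclopropane lactone 11 (not isolated), via allyl cation bromide 12 (not isolated)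
Conditions: DBU (1.4 equiv), NBS (1.2 equiv), CH2Cl2, 0 °C, 2 min, cold silica plug; filtrate into Rh2(esp)2 (0.5 mol %; esp = α,α,α′,α′-tetramethyl-1,3-benzenedipropionate), CH2Cl2, 0 °C; then PhSeSiMe3 (1.5 equiv), ZnBr2 (20 mol %), 0 to 25 °C
Reagents that add atoms: phenyl trimethylsilyl selenide C[Si](C)(C)[Se]c1ccccc1
Why: Proposed new method: NBS/DBU turns 9 into bromodiazoacetate 10, whose Rh2(esp)2 carbenoid adds to the tethered cyclopentene C=C (intramolecular [2+1] cycloaddition that closes the five-membered lactone ring in the usual allyl diazoacetate mode, new bonds C7a–C3a and C7a–C7) to give 11, and ZnBr2 then ionises the C–Br bond in concert with disrotatory two-electron electrocyclic opening of the shared C3a–C7 bond, so that the five-membered carbocycle takes up the carbene carbon and becomes the six-membered ring of allyl cation 12 (closure mode of this ring: one-carbon ring expansion by cleavage of the zero bridge of the bicyclo[3.1.0]hexane). The closest known reaction types are the cyclopropanation–ring expansion of indoles with halodiazoacetates, the heat- or silver-induced opening of 6,6-dihalobicyclo[3.1.0]hexanes to 2-halocyclohexenyl cations, and the one-carbon insertion into alkenes by rhodium carbenoids that carry a nucleofuge; new here are the lactone tether, the unactivated alkene and the selenium trap. The decisive selectivity, bromine endo on the cyclopropane, is secured by the substrate: the three-atom C3–O2–C1 tether can span the cyclopropane edge only cis, which puts C1 exo and bromine cis to C4 and C6, the Woodward–Hoffmann–DePuy arrangement in which these two carbons turn inward and a cis-cyclohexenyl cation can form, helped by strain release and by the tertiary terminus C3a. Both faces of the alkene lead to the same planar cation, so the facial selectivity of the cyclopropanation is irrelevant and the three stereocentres of 11 are erased. The only stereocentre kept, C7, is set by attack of the large, soft selenium nucleophile anti to the adjacent C6 isopropyl group, and attack at tertiary C3a is reversible under ZnBr2, so the isomer with the tetrasubstituted, conjugated C3a=C7a bond should accumulate. Proton loss from C6 or C4 is held back by the low temperature, the excess of nucleophile and reversible ion pairing with bromide.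

Step 6
Reactants: 13 (6R,7R)-6-isopropyl-7-(phenylselanyl)-4,5,6,7-tetrahydroisobenzofuran-1(3H)-one
Product: 16 (3aS,6R)-3a-hydroxy-6-isopropyl-3a,4,5,6-tetrahydroisobenzofuran-1(3H)-one, via allyl selenoxide 14 (not isolated), via allyl selenenate 15 (not isolated)
Conditions: 30 % H2O2 (5 equiv), pyridine (3 equiv), CH2Cl2, −20 to 20 °C
Reagents that add atoms: hydrogen peroxide OO
Why: Selenide oxidation and allylic selenoxide [2,3]-sigmatropic rearrangement (the selenium counterpart of the Mislow–Evans reaction) carry oxygen suprafacially from the α face of C7 to the α face of C3a, which sets the tertiary carbinol and should outrun syn elimination toward C6–H.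

Step 7
Reactants: 16 (3aS,6R)-3a-hydroxy-6-isopropyl-3a,4,5,6-tetrahydroisobenzofuran-1(3H)-one; 17 vinylmagnesium bromide
Product: 19 (3aS,6R,7R,7aS)-3a-hydroxy-6-isopropyl-7-vinylhexahydroisobenzofuran-1(3H)-one, via bis-silyl ketene acetal 18 (not isolated)
Conditions: CH2=CHMgBr (3.5 equiv), CuBr·SMe2 (20 mol %), TMSCl (5 equiv), THF, −78 to −30 °C; 1 M HCl, THF, 0 °C
Reagents that add atoms: vinylmagnesium bromide C=C[Mg]Br
Why: In this copper-catalysed, TMSCl-accelerated conjugate addition of a Grignard reagent to an s-cis alkylidene lactone, axial attack on C7 anti to the neighbouring isopropyl group sets C7, silylation blocks β-elimination and retro-aldol cleavage, and protonation of the ketene acetal gives the cis-fused lactone (C7a), which is also the product of equilibration.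

Step 8
Reactants: 19 (3aS,6R,7R,7aS)-3a-hydroxy-6-isopropyl-7-vinylhexahydroisobenzofuran-1(3H)-one
Product: 20 (3aS,6R,7R,7aS)-3a-hydroxy-6-isopropyl-1-oxooctahydroisobenzofuran-7-carbaldehyde
Conditions: O3, CH2Cl2/MeOH, −78 °C; Me2S, −78 to 20 °C
Reagents that add atoms: ozone [O-][O+]=O
Why: Ozonolysis with reductive work-up should be clean because the vinyl group is the only alkene, and the equatorial aldehyde is the stable epimer.

Step 9
Reactants: 20 (3aS,6R,7R,7aS)-3a-hydroxy-6-isopropyl-1-oxooctahydroisobenzofuran-7-carbaldehyde; 21 tert-butyl (triphenylphosphoranylidene)acetate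
Product: 23 tert-butyl (Z)-2-bromo-3-[(3aS,6R,7R,7aS)-3a-hydroxy-6-isopropyl-1-oxooctahydroisobenzofuran-7-yl]acrylate, via bromo ylide 22 (not isolated)
Conditions: 21 (1.5 equiv), NBS (1.5 equiv), CH2Cl2, −20 °C; then 20, 20 °C
Reagents that add atoms: tert-butyl (triphenylphosphoranylidene)acetate CC(C)(C)OC(=O)C=P(c1ccccc1)(c1ccccc1)c1ccccc1; N-bromosuccinimide O=C1CCC(=O)N1Br
Why: Wittig olefination with the stabilised bromo ylide made in situ places the ring trans to the ester (Z bromoacrylate) under neutral conditions that spare the aldehyde α-centre and the β-hydroxy lactone.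

Step 10
Reactants: 23 tert-butyl (Z)-2-bromo-3-[(3aS,6R,7R,7aS)-3a-hydroxy-6-isopropyl-1-oxooctahydroisobenzofuran-7-yl]acrylate; 5 (tributylstannyl)methanol
Product: 24 tert-butyl (E)-2-(hydroxymethyl)-3-[(3aS,6R,7S,7aS)-3a-hydroxy-6-isopropyl-1-oxooctahydroisobenzofuran-7-yl]acrylate
Conditions: 5 (1.5 equiv), Pd(PPh3)4 (10 mol %), toluene, 90 °C
Reagents that add atoms: (tributylstannyl)methanol CCCC[Sn](CO)(CCCC)CCCC
Why: Stille coupling proceeds with retention of alkene geometry, so CH2OH takes the place of bromine cis to the ring and the E enoate of the target results.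

Step 11
Reactants: 24 tert-butyl (E)-2-(hydroxymethyl)-3-[(3aS,6R,7S,7aS)-3a-hydroxy-6-isopropyl-1-oxooctahydroisobenzofuran-7-yl]acrylate
Product: 25 tert-butyl (E)-2-{[(tert-butyldimethylsilyl)oxy]methyl}-3-[(3aS,6R,7S,7aS)-3a-hydroxy-6-isopropyl-1-oxooctahydroisobenzofuran-7-yl]acrylate (the common monomer)
Conditions: TBSCl (1.2 equiv), imidazole (2.5 equiv), CH2Cl2, 0 °C
Reagents that add atoms: tert-butyldimethylsilyl chloride CC(C)(C)[Si](C)(C)Cl
Why: Silyl ether formation should be selective for the primary allylic alcohol, because the tertiary alcohol is inert to TBSCl/imidazole.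

Step 12
Reactants: 25 the common monomer
Product: 27 tert-butyl (E)-2-{[(tert-butyldimethylsilyl)oxy]methyl}-3-[(6R,7S)-6-isopropyl-1-oxo-1,3,4,5,6,7-hexahydroisobenzofuran-7-yl]acrylate, via tertiary mesylate 26 (not isolated)
Conditions: MsCl (3 equiv), Et3N (5 equiv), CH2Cl2, 0 °C; then DBU (2 equiv), 0 to 20 °C
Reagents that add atoms: none
Why: Mesylation through sulfene is followed by E1cB elimination via the lactone enolate, and because the equatorial mesylate has no antiperiplanar hydrogen only the conjugated tetrasubstituted butenolide of ring B should form, with C6 and C7 untouched.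

Step 13
Reactants: 27 tert-butyl ester of the ring B half
Product: 29 (E)-2-{[(tert-butyldimethylsilyl)oxy]methyl}-3-[(6R,7S)-6-isopropyl-1-oxo-1,3,4,5,6,7-hexahydroisobenzofuran-7-yl]acrylic acid, via trimethylsilyl ester 28 (not isolated)
Conditions: TMSOTf (3 equiv), 2,6-lutidine (4.5 equiv), CH2Cl2, 0 °C; pH 5 buffer
Reagents that add atoms: none
Why: Silyl triflate-mediated cleavage of a tert-butyl ester (loss of isobutene, hydrolysis of the silyl ester on work-up) is a known way to free the acid while a primary TBS ether and a butenolide stay intact.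

Step 14
Reactants: 25 the common monomer
Product: 30 potassium salt of the ring-opened monomer: the cyclohexane carboxylate with 3a-OH α, CH2OH β, carboxylate β, side chain α and isopropyl β
Conditions: KOH (1.0 equiv), THF/H2O, 0 °C; freeze-drying
Reagents that add atoms: potassium hydroxide [K+].[OH-]
Why: Saponification with one equivalent of hydroxide should open only the γ-lactone (tert-butyl enoate and silyl ether are inert), and as a carboxylate the product can neither relactonise nor undergo retro-aldol cleavage.

Step 15
Reactants: 29 ring B acid; 30 potassium salt of the ring-opened monomer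
Product: 32 bis-TBS ether, mono-tert-butyl ester of the target, via acyl imidazolide 31 (not isolated)
Conditions: 29, 1,1'-carbonyldiimidazole (1.1 equiv), THF, 20 °C; then 30 (1.0 equiv), DBU (0.3 equiv), DMF, 0 to 20 °C; cold 0.1 M HCl to pH 3–4
Reagents that add atoms: none
Why: In this esterification through an acyl imidazolide the primary alcohol is the only competent nucleophile, since the tertiary alcohol is too hindered and acyl transfer to the carboxylate is uphill against imidazolide; unreacted 30 returns to 25 on acidification and can be reused.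

Step 16
Reactants: 32 bis-TBS ether, mono-tert-butyl ester of the target
Product: 33 target CNP0071646.2
Conditions: TFA/CH2Cl2/H2O (9:9:1), 0 to 20 °C; evaporation; aq NaHCO3/MeOH, then pH 3
Reagents that add atoms: none
Why: Acidolysis removes the tert-butyl ester and both primary silyl ethers in one operation, the tertiary carbinol being protected from ionisation by its two electron-withdrawing neighbours, and the brief bicarbonate treatment cleaves any trifluoroacetates.

## Compound list

1 | cyclopent-2-en-1-one | O=C1C=CCC1 | starting material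
2 | diisopropylzinc | CC(C)[Zn]C(C)C | starting material
3 | isopropylzinc (R)-3-isopropylcyclopent-1-en-1-olate | CC(C)[C@H]1CCC(O[Zn]C(C)C)=C1 | intermediate
4 | (R)-3-isopropylcyclopent-1-en-1-yl trifluoromethanesulfonate | CC(C)[C@H]1CCC(OS(=O)(=O)C(F)(F)F)=C1 | intermediate
5 | (tributylstannyl)methanol | CCCC[Sn](CO)(CCCC)CCCC | starting material
6 | [(R)-3-isopropylcyclopent-1-en-1-yl]methanol | CC(C)[C@H]1CCC(CO)=C1 | intermediate
7 | bromoacetyl bromide | BrCC(=O)Br | starting material
8 | [(R)-3-isopropylcyclopent-1-en-1-yl]methyl 2-bromoacetate | CC(C)[C@H]1CCC(COC(=O)CBr)=C1 | intermediate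
9 | [(R)-3-isopropylcyclopent-1-en-1-yl]methyl 2-diazoacetate | CC(C)[C@H]1CCC(COC(=O)C=[N+]=[N-])=C1 | intermediate
10 | [(R)-3-isopropylcyclopent-1-en-1-yl]methyl 2-bromo-2-diazoacetate | CC(C)[C@H]1CCC(COC(=O)C(Br)=[N+]=[N-])=C1 | intermediate
11 | tricyclic 6-bromobicyclo[3.1.0]hexane (cyclopropane anti to isopropyl) whose C6 carbonyl and bridgehead CH2O are joined as a γ-lactone, bromine endo | CC(C)[C@H]1CC[C@]23COC(=O)[C@@]2(Br)[C@H]13 | intermediate
12 | (R)-6-isopropyl-1-oxo-1,3,4,5,6,7-hexahydroisobenzofuran-7-ylium bromide (allyl cation C7–C7a–C3a) | CC(C)[C@H]1CCC2=C(C(=O)OC2)[CH+]1.[Br-] | intermediate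
13 | (6R,7R)-6-isopropyl-7-(phenylselanyl)-4,5,6,7-tetrahydroisobenzofuran-1(3H)-one (Se α, isopropyl β) | c1ccccc1[Se][C@H]1C2=C(CC[C@@H]1C(C)C)COC2=O | intermediate
14 | selenoxide of 13 | O=[Se](c1ccccc1)[C@H]1C2=C(CC[C@@H]1C(C)C)COC2=O | intermediate
15 | 3a-O-phenylselenenate of 16 | CC(C)[C@H]1CC[C@@]2(O[Se]c3ccccc3)COC(=O)C2=C1 | intermediate
16 | (3aS,6R)-3a-hydroxy-6-isopropyl-3a,4,5,6-tetrahydroisobenzofuran-1(3H)-one (OH α) | CC(C)[C@H]1CC[C@@]2(O)COC(=O)C2=C1 | intermediate
17 | vinylmagnesium bromide | C=C[Mg]Br | starting material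
18 | 1,3a-bis(trimethylsilyloxy) ketene acetal of 19 | CC(C)[C@H]1CC[C@@]2(O[Si](C)(C)C)COC(O[Si](C)(C)C)=C2[C@@H]1C=C | intermediate
19 | (3aS,6R,7R,7aS)-3a-hydroxy-6-isopropyl-7-vinylhexahydroisobenzofuran-1(3H)-one (vinyl α, cis-fused lactone on the β face) | CC(C)[C@H]1CC[C@@]2(O)COC(=O)[C@H]2[C@@H]1C=C | intermediate
20 | (3aS,6R,7R,7aS)-3a-hydroxy-6-isopropyl-1-oxooctahydroisobenzofuran-7-carbaldehyde | CC(C)[C@H]1CC[C@@]2(O)COC(=O)[C@H]2[C@@H]1C=O | intermediate
21 | tert-butyl (triphenylphosphoranylidene)acetate | CC(C)(C)OC(=O)C=P(c1ccccc1)(c1ccccc1)c1ccccc1 | starting material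
22 | tert-butyl bromo(triphenylphosphoranylidene)acetate | CC(C)(C)OC(=O)C(Br)=P(c1ccccc1)(c1ccccc1)c1ccccc1 | intermediate
23 | tert-butyl (Z)-2-bromo-3-[(3aS,6R,7R,7aS)-3a-hydroxy-6-isopropyl-1-oxooctahydroisobenzofuran-7-yl]acrylate | CC(C)[C@H]1CC[C@@]2(O)COC(=O)[C@H]2[C@@H]1/C=C(\Br)C(=O)OC(C)(C)C | intermediate
24 | tert-butyl (E)-2-(hydroxymethyl)-3-[(3aS,6R,7S,7aS)-3a-hydroxy-6-isopropyl-1-oxooctahydroisobenzofuran-7-yl]acrylate | CC(C)[C@H]1CC[C@@]2(O)COC(=O)[C@H]2[C@@H]1/C=C(\CO)C(=O)OC(C)(C)C | intermediate
25 | TBS ether of 24 (common monomer) | CC(C)[C@H]1CC[C@@]2(O)COC(=O)[C@H]2[C@@H]1/C=C(\CO[Si](C)(C)C(C)(C)C)C(=O)OC(C)(C)C | intermediate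
26 | 3a-O-mesylate of 25 | CC(C)[C@H]1CC[C@@]2(OS(C)(=O)=O)COC(=O)[C@H]2[C@@H]1/C=C(\CO[Si](C)(C)C(C)(C)C)C(=O)OC(C)(C)C | intermediate
27 | tert-butyl (E)-2-{[(tert-butyldimethylsilyl)oxy]methyl}-3-[(6R,7S)-6-isopropyl-1-oxo-1,3,4,5,6,7-hexahydroisobenzofuran-7-yl]acrylate | CC(C)(C)OC(=O)/C(=C/[C@H]1C2=C(CC[C@@H]1C(C)C)COC2=O)CO[Si](C)(C)C(C)(C)C | intermediate
28 | trimethylsilyl ester corresponding to 27 | C[Si](C)(C)OC(=O)/C(=C/[C@H]1C2=C(CC[C@@H]1C(C)C)COC2=O)CO[Si](C)(C)C(C)(C)C | intermediate
29 | (E)-2-{[(tert-butyldimethylsilyl)oxy]methyl}-3-[(6R,7S)-6-isopropyl-1-oxo-1,3,4,5,6,7-hexahydroisobenzofuran-7-yl]acrylic acid | OC(=O)/C(=C/[C@H]1C2=C(CC[C@@H]1C(C)C)COC2=O)CO[Si](C)(C)C(C)(C)C | intermediate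
30 | potassium salt of the ring-opened monomer | CC(C)[C@H]1CC[C@@](O)(CO)[C@@H](C(=O)[O-])[C@@H]1/C=C(\CO[Si](C)(C)C(C)(C)C)C(=O)OC(C)(C)C.[K+] | intermediate
31 | acyl imidazolide of 29 | O=C(n1ccnc1)/C(=C/[C@H]1C2=C(CC[C@@H]1C(C)C)COC2=O)CO[Si](C)(C)C(C)(C)C | intermediate
32 | bis-TBS ether, mono-tert-butyl ester of the target | CC(C)[C@H]1CC[C@@](O)(COC(=O)/C(=C/[C@H]2C3=C(CC[C@@H]2C(C)C)COC3=O)CO[Si](C)(C)C(C)(C)C)[C@@H](C(=O)O)[C@@H]1/C=C(\CO[Si](C)(C)C(C)(C)C)C(=O)OC(C)(C)C | intermediate
33 | CNP0071646.2 | CC(C)[C@H]1CC[C@@](O)(COC(=O)/C(=C/[C@H]2C3=C(CC[C@@H]2C(C)C)COC3=O)CO)[C@@H](C(=O)O)[C@@H]1/C=C(\CO)C(=O)O | target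

## Step count and risks

Total step count: 16. Longest linear sequence: 15 steps (steps 1–13, 15, 16).

### 1. Step 5 (proposed new method)

What may go wrong:
- bromination of the ring alkene while the diazo ester is halogenated
- sluggish ionisation of a bromocyclopropane that carries an acceptor on the departing carbon
- proton loss from C6 or C4 of the allyl cation, with loss of the isopropyl stereocentre
- poor facial selectivity of the selenium capture

The fallback uses known chemistry. It keeps the enlargement of the five-membered to the six-membered ring but uses dibromocarbene and brings in the carboxyl carbon later as CO. It sets out from 6 and comes back to the route at 16. Alcohol 6 is silylated (TBSCl, imidazole) to the silyl ether F1. Phase-transfer dibromocarbene addition (CHBr3, 50 % NaOH, BnEt3NCl) anti to the isopropyl group gives the dibromobicyclohexane F2. Warming F2 with PhSeSiMe3 and ZnBr2 triggers the classical electrocyclic opening of a gem-dibromocyclopropane, and the 2-bromocyclohexenyl cation is trapped anti to isopropyl as the bromo allyl selenide F3. H2O2/pyridine and the [2,3] shift give the tertiary allylic alcohol F4, and Bu4NF frees the bromo diol F5. Carbonylative lactonisation of the vinyl bromide (Pd(PPh3)4, CO, Et3N, DMF, 60 °C) then closes the alkylidene lactone 16.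

### 2. Step 15

What may go wrong:
- slow acylation of the hindered, neopentyl-type primary alcohol
- acyl transfer to the carboxylate followed by relactonisation with release of the ring B acid
- deconjugation of the activated acid by γ-deprotonation at C7

The fallback masks the ring A carboxyl as an amide instead of a salt. It sets out from 25 and 29 and comes back at 32. Lactone 25 is opened with MeONHMe·HCl/AlMe3 to the hydroxy Weinreb amide F6, a type of compound that is routinely handled without relactonisation. Esterification with 29 (2-methyl-6-nitrobenzoic anhydride, DMAP, Et3N) gives the amide ester F7. Cp2Zr(H)Cl reduces the amide chemoselectively to the aldehyde F8, and Pinnick oxidation (NaClO2, NaH2PO4, 2-methyl-2-butene) gives 32.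

### 3. Step 7

What may go wrong:
- β-elimination of the C3a oxygen from the enolate, which leads straight to the butenolide series
- 1,2-addition to the lactone
- eroded facial selectivity, because the incoming group is syn-axial to the C3a oxygen

The fallback replaces the organometallic addition by a radical one. It sets out from 16 and comes back at 20. Photocatalytic hydrogen-atom abstraction from 1,3-dioxolane ((Bu4N)4W10O32, 390 nm, MeCN/1,3-dioxolane) and Giese addition of the nucleophilic dioxolanyl radical to C7, anti to isopropyl and under neutral conditions, give the dioxolane F9. Mild acid hydrolysis (1 M HCl, THF) then gives aldehyde 20 without passing through 19.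

## Further compounds

F1 | step 5 | tert-butyl{[(R)-3-isopropylcyclopent-1-en-1-yl]methoxy}dimethylsilane | CC(C)[C@H]1CCC(CO[Si](C)(C)C(C)(C)C)=C1
F2 | step 5 | 6,6-dibromo-1-[(tert-butyldimethylsilyloxy)methyl]-4-isopropylbicyclo[3.1.0]hexane, cyclopropane anti to isopropyl | CC(C)[C@H]1CC[C@]2(CO[Si](C)(C)C(C)(C)C)C(Br)(Br)[C@H]12
F3 | step 5 | 2-bromo-1-[(tert-butyldimethylsilyloxy)methyl]-4-isopropyl-3-(phenylselanyl)cyclohex-1-ene, Se trans to isopropyl | c1ccccc1[Se][C@H]1C(Br)=C(CO[Si](C)(C)C(C)(C)C)CC[C@@H]1C(C)C
F4 | step 5 | 2-bromo-1-[(tert-butyldimethylsilyloxy)methyl]-4-isopropylcyclohex-2-en-1-ol, OH trans to isopropyl | CC(C)[C@H]1CC[C@@](O)(CO[Si](C)(C)C(C)(C)C)C(Br)=C1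
F5 | step 5 | 2-bromo-1-(hydroxymethyl)-4-isopropylcyclohex-2-en-1-ol, OH trans to isopropyl | CC(C)[C@H]1CC[C@@](O)(CO)C(Br)=C1
F6 | step 15 | N-methoxy-N-methylamide of the ring-opened monomer | CC(C)[C@H]1CC[C@@](O)(CO)[C@@H](C(=O)N(C)OC)[C@@H]1/C=C(\CO[Si](C)(C)C(C)(C)C)C(=O)OC(C)(C)C
F7 | step 15 | ester of F6 with acid 29 | CC(C)[C@H]1CC[C@@](O)(COC(=O)/C(=C/[C@H]2C3=C(CC[C@@H]2C(C)C)COC3=O)CO[Si](C)(C)C(C)(C)C)[C@@H](C(=O)N(C)OC)[C@@H]1/C=C(\CO[Si](C)(C)C(C)(C)C)C(=O)OC(C)(C)C
F8 | step 15 | ring A aldehyde corresponding to 32 | CC(C)[C@H]1CC[C@@](O)(COC(=O)/C(=C/[C@H]2C3=C(CC[C@@H]2C(C)C)COC3=O)CO[Si](C)(C)C(C)(C)C)[C@@H](C=O)[C@@H]1/C=C(\CO[Si](C)(C)C(C)(C)C)C(=O)OC(C)(C)C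
F9 | step 7 | 7-(1,3-dioxolan-2-yl)-3a-hydroxy-6-isopropylhexahydroisobenzofuran-1(3H)-one, configuration as in 20 | CC(C)[C@H]1CC[C@@]2(O)COC(=O)[C@H]2[C@@H]1C1OCCO1
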